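The synthesis rests on disconnecting C7–C8 of ring A and reconnecting C7 to C10. This contracts the spiro[5.5] core to an achiral spiro[3.5] cyclobutanol. The feature exploited is that the spiro carbon C6 carries two ring A methylenes, C7 and C11, so its configuration depends only on which of them stays bonded to C10. In one operation a chiral monovalent rhodium catalyst breaks one of the two enantiotopic cyclobutane bonds, joins the freed C7 to the isopropenyl terminus C8, closes ring A and fixes C6. The precursor is a 1-isopropenylcyclobutanol, spiro-fused at C6 to the ketal-masked ring B derived from ketoisophorone.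

Key step: step 6

Numbering used throughout: ring B = C1 [=C(CH3)], C2 (=CH), C3 (CHOH), C4 (CHBr), C5 (CMe2), C6 (spiro centre). Ring A = C6, C7 (CH2), C8 (CH2), C9 [=C(CH3)], C10 (=CBr), C11 (CH2).

Target stereochemistry: (3S,4S,6S). OH and Br are trans (both equatorial), and Br lies on the ring B face that carries C11. The C6 descriptor switches between R and S along the route only because substituent priorities change. The spatial arrangement set in step 6 is kept.

The DTBM-SEGPHOS enantiomer in step 6 is the one that breaks C7–C10 in the diastereomer 10 that is used; the sense of induction cannot be derived safely, and both hands of the ligand are equally available.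

Design remarks:
- Compound 10 is achiral but exists as two diastereomers. The catalyst reads the carbinol centre, so the two diastereomers should give opposite C6 configurations. Only one diastereomer is therefore carried into step 6.
- Hydride addition to the C3 ketone is expected anti to the axial C5 methyl group, which gives the cis-bromohydrin. The trans relationship of the target is therefore reached by reduction followed by inversion at C3, not by direct reduction.

Step 1
Reactants: 1 ketoisophorone; 2 ethylene glycol
Product: 3 ketoisophorone C3 monoketal (7,9,9-trimethyl-1,4-dioxaspiro[4.5]dec-6-en-8-one)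
Conditions: p-TsOH·H2O (cat.), toluene, reflux, Dean–Stark trap
Reagents that add atoms: none
Why: Acid-catalysed ketalisation with water removal is site-selective because the C6 carbonyl is screened by the C5 gem-dimethyl group and the C1 methyl group, so only the C3 carbonyl reacts and the alkene stays conjugated with the remaining ketone.

Step 2
Reactants: 3 ketoisophorone C3 monoketal
Product: 4 C6-methylene diene (7,9,9-trimethyl-8-methylidene-1,4-dioxaspiro[4.5]dec-6-ene)
Conditions: Ph3PCH3Br, KOtBu, toluene, 23 → 100 °C
Reagents that add atoms: methyltriphenylphosphonium bromide, C[P+](c1ccccc1)(c1ccccc1)c1ccccc1.[Br-]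
Why: Wittig methylenation under forcing conditions suits this hindered ketone because it has no acidic C–H that the ylide could remove, so 1,2-addition and collapse to the exocyclic C6 methylene is the only productive pathway.

Step 3
Reactants: 4 C6-methylene diene; 5 trichloroacetyl chloride
Product: 7 racemic dichlorocyclobutanone (four-membered ring C6–CCl2–C(=O)–CH2 spiro at C6), via dichloroketene 6 (not isolated)
Conditions: Zn–Cu, Et2O–DME, 0 → 23 °C, slow addition of 5
Reagents that add atoms: none
Why: In this ketene–alkene [2+2] cycloaddition the electrophilic ketene carbonyl carbon bonds to the open CH2 terminus while charge builds at the tertiary allylic C6, so CCl2 closes on C6, the carbonyl ends up opposite the spiro carbon, the ketal-flanked C1=C2 bond stays untouched, DME ties up ZnCl2, and the racemic C6 centre is erased in step 4.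

Step 4
Reactants: 7 racemic dichlorocyclobutanone
Product: 8 achiral spiro cyclobutanone (C6 flanked by two equivalent CH2 groups and C=O opposite C6)
Conditions: Zn, NH4Cl, MeOH, 23 °C
Reagents that add atoms: none
Why: Zinc-mediated reductive dehalogenation of an α,α-dichloroketone runs through zinc enolates that NH4Cl protonates, the medium is mild enough for the ketal, and the product has equivalent C7 and C11 methylenes and hence no stereocentre.

Step 5
Reactants: 8 achiral spiro cyclobutanone; 9 isopropenylmagnesium bromide
Product: 10 1-isopropenyl spiro cyclobutanol (achiral; isopropenyl cis to C1 and OH cis to C5)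
Conditions: THF, −78 → 0 °C; then H2O; chromatographic removal of the other diastereomer
Reagents that add atoms: none
Why: Grignard 1,2-addition to the strained and highly electrophilic cyclobutanone is fast at low temperature, and approach over the planar C1(CH3)=C2 side instead of the C5 gem-dimethyl side should place the isopropenyl group cis to C1.

Step 6
Reactants: 10 1-isopropenyl spiro cyclobutanol
Product: 11 (6R,9S)-spiro[5.5] C10 ketone (C3 ethylene ketal; C9 methyl equatorial)
Conditions: [Rh(OH)(cod)]2 (2.5 mol %), the appropriate hand of DTBM-SEGPHOS (6 mol %), toluene, 100 °C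
Reagents that add atoms: none
Why: Proposed new method: The tertiary alcohol displaces hydroxide on monovalent rhodium, relief of ring strain drives β-carbon elimination across C7–C10, and the neopentyl alkylrhodium, which cannot undergo β-hydride elimination since its β-carbon C6 bears no hydrogen, inserts the tethered isopropenyl ketone so that C7 bonds to C8, after which the oxa-π-allyl rhodium enolate takes a proton from the next molecule of 10 and the cycle closes. The closest known reaction type is the enantioselective rhodium-catalysed β-carbon elimination of prochiral tert-cyclobutanols, including the two-carbon ring expansion of 1-allenylcyclobutanols to cyclohexenones with quaternary stereocentres, and a plain 1-alkenyl carbinol as internal acceptor is the extension. Ring A closes in the 6-endo-trig mode. C6 is set by the ligand, whose pocket tells the C7–C10 and C11–C10 bonds apart through the steric contrast between the planar C1(CH3)=C2 side and the gem-dimethyl C5 side of ring B in a single diastereomer of 10, whereas C9 is set by enolate protonation with drift to the equatorial methyl epimer and is erased in step 7. The step needs 6-endo over 5-exo closure, which the enone polarisation (electrophilic, unsubstituted C8) and the methyl group on C9 should secure, and it needs ring closure to outrun 1,3- and 1,4-rhodium migration, which the ketal-shielded C2–H and the close conjugated acceptor favour.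

Step 7
Reactants: 11 (6R,9S)-spiro[5.5] C10 ketone
Product: 13 (6R)-C10 enol triflate with the C9=C10 double bond, via bromomagnesium enolate 12 (not isolated)
Conditions: iPr2NMgBr (from iPr2NH and EtMgBr), Et2O–THF, 23 °C; then PhNTf2, 40 °C
Reagents that add atoms: N-phenylbis(trifluoromethanesulfonimide), O=S(=O)(N(c1ccccc1)S(=O)(=O)C(F)(F)F)C(F)(F)F; ethylmagnesium bromide, CC[Mg]Br (supplies the MgBr of 12 only)
Why: Thermodynamic enolate formation followed by O-sulfonylation works here because the magnesium amide equilibrates the enolates towards the tetrasubstituted C9=C10 isomer, which is further favoured since C11 is a crowded neopentyl position, and the C9 stereocentre disappears.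

Step 8
Reactants: 13 (6R)-C10 enol triflate
Product: 14 (6R)-C10 vinyl bromide (C3 ethylene ketal)
Conditions: [Cp*Ru(MeCN)3]OTf (5 mol %), LiBr, 1,3-dimethyl-2-imidazolidinone, 80 °C
Reagents that add atoms: lithium bromide, [Li+].[Br-]
Why: Ruthenium-catalysed triflate-to-halide exchange of alkenyl triflates replaces C10–OTf by C10–Br without moving the ring alkene, under neutral conditions that leave the ketal and the C1=C2 bond alone.

Step 9
Reactants: 14 (6R)-C10 vinyl bromide
Product: 15 (6R)-ring B enone (10-bromo-1,5,5,9-tetramethylspiro[5.5]undeca-1,9-dien-3-one)
Conditions: 1 M HCl, THF, 23 °C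
Reagents that add atoms: water, O
Why: Acid-catalysed ketal hydrolysis releases the C3 ketone in conjugation with C1=C2, and neither the vinyl bromide nor the quaternary C6 is acid-sensitive.

Step 10
Reactants: 15 (6R)-ring B enone
Product: 17 (4S,6S)-C4 bromoenone (Br equatorial and cis to C11), via silyl dienol ether 16 (not isolated)
Conditions: Me3SiCl, LiN(SiMe3)2, THF, −78 °C; NBS, THF, −78 → 0 °C; then Et3N (cat.), CH2Cl2, 23 °C
Reagents that add atoms: N-bromosuccinimide, O=C1CCC(=O)N1Br; chlorotrimethylsilane, C[Si](C)(C)Cl (supplies the silyl group of 16 only)
Why: Kinetic α′-deprotonation with in situ silylation gives the cross-conjugated silyl dienol ether, NBS brominates its C4 terminus (silyl enol ether halogenation), and because C4 stays epimerisable the amine should funnel the product to the equatorial bromide of the preferred ring B half-chair, in which C7 is pseudoaxial so that the C1 methyl group leans over the flat C10 instead of the axial C8–H, which places Br cis to C11.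

Step 11
Reactants: 17 (4S,6S)-C4 bromoenone
Product: 18 (3R,4S,6S)-cis-bromohydrin (OH pseudoaxial and Br equatorial)
Conditions: iBu2AlH, CH2Cl2, −78 °C; then H2O
Reagents that add atoms: none
Why: In this 1,2-reduction of the enone by a bulky aluminium hydride the axial C5 methyl group blocks the C3 face on which bromine lies, so hydride should arrive from the opposite face and give the alcohol cis to bromine, an arrangement that cannot close to an epoxide.

Step 12
Reactants: 18 (3R,4S,6S)-cis-bromohydrin
Product: 20 target (3S,4S,6S)-4,10-dibromo-1,5,5,9-tetramethylspiro[5.5]undeca-1,9-dien-3-ol, via C3 formate 19 (not isolated)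
Conditions: HCO2H, PPh3, DIAD, THF, 0 → 23 °C; then MeOH, KHCO3 (cat.), 23 °C
Reagents that add atoms: formic acid, O=CO
Why: In the Mitsunobu reaction formate displaces the allylic alkoxyphosphonium group with inversion from the open face anti to the axial C5 methyl group, which sets (3S) trans to bromine, and the labile formate is then removed by bicarbonate-catalysed methanolysis, too mild to trigger epoxide formation from the diequatorial bromohydrin.

Compound list
1 | ketoisophorone (2,6,6-trimethylcyclohex-2-ene-1,4-dione) | CC1=CC(=O)CC(C)(C)C1=O | starting material
2 | ethylene glycol | OCCO | starting material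
3 | ketoisophorone C3 monoketal (7,9,9-trimethyl-1,4-dioxaspiro[4.5]dec-6-en-8-one) | CC1=CC2(OCCO2)CC(C)(C)C1=O | intermediate
4 | C6-methylene diene (7,9,9-trimethyl-8-methylidene-1,4-dioxaspiro[4.5]dec-6-ene) | CC1=CC2(OCCO2)CC(C)(C)C1=C | intermediate
5 | trichloroacetyl chloride | ClC(Cl)(Cl)C(Cl)=O | starting material
6 | dichloroketene | ClC(Cl)=C=O | intermediate
7 | racemic dichlorocyclobutanone, CCl2 bonded to C6 | CC1=CC2(OCCO2)CC(C)(C)C13CC(=O)C3(Cl)Cl | intermediate
8 | achiral spiro cyclobutanone | CC1=CC2(OCCO2)CC(C)(C)C13CC(=O)C3 | intermediate
9 | isopropenylmagnesium bromide | CC(=C)[Mg]Br | starting material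
10 | 1-isopropenyl spiro cyclobutanol, achiral, isopropenyl cis to C1 | CC1=CC2(OCCO2)CC(C)(C)[C@@]13C[C@@](O)(C(C)=C)C3 | intermediate
11 | (6R,9S)-spiro[5.5] C10 ketone, C3 ethylene ketal, C9 methyl equatorial | CC1=CC2(OCCO2)CC(C)(C)[C@]13CC[C@H](C)C(=O)C3 | intermediate
12 | (6R)-bromomagnesium C9=C10 enolate | CC1=CC2(OCCO2)CC(C)(C)[C@]13CCC(C)=C(O[Mg]Br)C3 | intermediate
13 | (6R)-C10 enol triflate | CC1=CC2(OCCO2)CC(C)(C)[C@]13CCC(C)=C(OS(=O)(=O)C(F)(F)F)C3 | intermediate
14 | (6R)-C10 vinyl bromide, C3 ethylene ketal | CC1=CC2(OCCO2)CC(C)(C)[C@]13CCC(C)=C(Br)C3 | intermediate
15 | (6R)-10-bromo-1,5,5,9-tetramethylspiro[5.5]undeca-1,9-dien-3-one | CC1=CC(=O)CC(C)(C)[C@]12CCC(C)=C(Br)C2 | intermediate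
16 | (6S)-C3 trimethylsilyl dienol ether (C1=C2 and C3=C4) | CC1=CC(O[Si](C)(C)C)=CC(C)(C)[C@]12CCC(C)=C(Br)C2 | intermediate
17 | (4S,6S)-4,10-dibromo-1,5,5,9-tetramethylspiro[5.5]undeca-1,9-dien-3-one | CC1=CC(=O)[C@@H](Br)C(C)(C)[C@]12CCC(C)=C(Br)C2 | intermediate
18 | (3R,4S,6S)-cis-bromohydrin | CC1=C[C@@H](O)[C@@H](Br)C(C)(C)[C@]12CCC(C)=C(Br)C2 | intermediate
19 | (3S,4S,6S)-C3 formate | CC1=C[C@H](OC=O)[C@@H](Br)C(C)(C)[C@]12CCC(C)=C(Br)C2 | intermediate
20 | (3S,4S,6S)-4,10-dibromo-1,5,5,9-tetramethylspiro[5.5]undeca-1,9-dien-3-ol | CC1=C[C@H](O)[C@@H](Br)C(C)(C)[C@]12CCC(C)=C(Br)C2 | target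

Total step count: 12. Longest linear sequence: 12 steps (1 → 20).

Steps most likely to fail

1. Step 6 (key step).
- What may go wrong: closure of the alkylrhodium in the 5-exo sense; its loss through protonation or through 1,3- or 1,4-rhodium migration before C7 reaches C8; or weak discrimination between the two ring bonds.
- Fallback with known chemistry only, setting out from 10 and returning at 13: the event is split into two known operations. The palladium-catalysed enantioselective ring-opening alkenylation of tert-cyclobutanols uses Pd(OAc)2, a chiral ferrocenyl P,N-ligand, Cs2CO3 and vinyl bromide in toluene. Zerovalent palladium adds oxidatively to the bromide, and the divalent palladium alkoxide undergoes β-carbon elimination. This breaks the same C7–C10 bond and forms C7–C8 by reductive elimination, giving the C6-allyl isopropenyl ketone F1. Ring-closing metathesis with the second-generation Grubbs catalyst then closes ring A at C8=C9 to the spiro 2-methylcyclohexenone F2. Conjugate reduction with LiBH(sBu)3 gives the regiodefined lithium C9=C10 enolate F3, which is trapped with PhNTf2 to rejoin the route at 13. This bypasses 11 and 12.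

2. Step 10.
- What may go wrong: too small a bias at C4, because the two faces of ring B differ only through the remote difference between C7 and C11; and halogen scrambling during the equilibration.
- Fallback, setting out from 15 and returning at 17: C4 is set by C–H bond formation instead of C–Br bond formation. Compound 15 is silylated and brominated as in step 10 (through 16), but the amine treatment is left out. Attack anti to the axial C5 methyl group is then expected to leave the C4-epimeric bromoenone F4. LiN(SiMe3)2 at −78 °C converts it into the lithium bromodienolate F5. The bulky proton source 2,6-di-tert-butyl-4-methylphenol should then protonate C4 from that same open face, which pushes bromine into the equatorial position of 17.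

3. Step 12.
- What may go wrong: slow activation of the crowded pseudoaxial hydroxyl group; and anti elimination across C3–C4 (the axial C4–H is antiperiplanar to the leaving group) in competition with substitution.
- Fallback, setting out from 17 and returning at 20: kinetic reduction plus inversion is replaced by thermodynamic control. The method is a Meerwein–Ponndorf–Verley reduction with Al(OiPr)3 in iPrOH–toluene, with a little acetone kept in the flask. Reversible hydride transfer should then let the carbinol settle in the pseudoequatorial (3S) position, free of the syn-axial contact with the C5 methyl group. Compounds 18 and 19 are skipped and no new compound is made (F0).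

Further compounds
F1 | step 6 | (6R)-C6-allyl isopropenyl ketone (C6 bears CH2CH=CH2 and CH2C(=O)C(CH3)=CH2; C3 ethylene ketal) | CC1=CC2(OCCO2)CC(C)(C)[C@@]1(CC=C)CC(=O)C(C)=C
F2 | step 6 | (6R)-spiro 2-methylcyclohexenone (C8=C9 and C10=O; C3 ethylene ketal) | CC1=CC2(OCCO2)CC(C)(C)[C@]13CC=C(C)C(=O)C3
F3 | step 6 | (6R)-lithium C9=C10 enolate | CC1=CC2(OCCO2)CC(C)(C)[C@]13CCC(C)=C([O-])C3.[Li+]
F4 | step 10 | (4R,6S)-C4-epimeric bromoenone | CC1=CC(=O)[C@H](Br)C(C)(C)[C@]12CCC(C)=C(Br)C2
F5 | step 10 | (6S)-lithium bromodienolate | CC1=CC([O-])=C(Br)C(C)(C)[C@]12CCC(C)=C(Br)C2.[Li+]
F0 | step 12 | none | none
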